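Elm stood higher than oak at 8.00 d, 26% against 15%, and elm had twice the reagent. You asked for a quick number on oak and guessed that more reagent was the cure. I tested that guess.

| setting | oak | elm | flask |
|---|---|---|---|
| starting material | 0.42 M | 0.42 M | 0.42 M |
| reagent | 1.8 equiv | 3.6 equiv | 1.80 equiv |
| second substrate | 1 equiv | 1 equiv | 1.00 equiv |
| free catalyst | 20 mol% | 20 mol% | 20 mol% |
| temperature | 35 °C | 20 °C | 35 °C |
| remark | the very flask that is asked about, followed so far | run made earlier |  |
| time |  |  | 8.0 d |

| oak: time / d | oak: target / % | elm: time / d | elm: target / % |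
|---|---|---|---|
| 0.625 | 9 | 8.00 | 26 |
| 1.04 | 10 | 15.0 | 30 |
| 1.67 | 10 | 25.0 | 33 |
| 2.50 | 15 | 30.0 | 32 |
| 3.00 | 10 | 40.0 | 31 |
| 5.00 | 15 | 50.0 | 33 |
| 8.00 | 15 | 60.0 | 34 |

(each reading ± 1.5 percentage points)

- target that was removed still counts
- what may be going on: starting material + reagent + free catalyst -> free catalyst + target; second substrate + reagent + free catalyst -> free catalyst + second product; 2 second substrate -> homo dimer; starting material <-> dormant form; 2 free catalyst -> spent catalyst
- additions bring no volume worth counting

- beta: change nothing and wait 4.0 d more
- zeta: at 8.0 d add reagent, 100% of the amount charged, then wait 4.0 d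
- epsilon: at 8.0 d take out 90% of the target then present, then wait 4.0 d
- delta: at 8.0 d raise the temperature by 20 K, then wait 4.0 d
- gamma: at 8.0 d add free catalyst, 100% of the amount charged, then wait 4.0 d

- target, in percent of the starting material first charged, at 8.0 d
- the remedy with the largest gain of target, or "none" below 2 percentage points (beta / zeta / epsilon / delta / gamma / none)
- target present, with what was taken out counted in, in percent of the starting material first charged, after zeta
- target present, with what was taken out counted in, in percent of the starting material first charged, after epsilon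

1. Oak had c(reagent) = 0.756 M. I divided the target share by c(reagent), and again by one minus half that share, the mean part of the starting material not yet turned to target. I called this the reach 0.215 M⁻¹.

2. Elm, at 20 °C rather than 35 °C, gave a reach of 0.198 M⁻¹, close to oak's. So in these two runs, which differed in temperature as well, target at 8.00 d went with c(reagent).

3. For now I kept oak's reading, 15%.

4. Free catalyst dies in pairs, a second-order deactivation, so late on it falls roughly as one over time. Target then gains equal steps per equal factor of time. Oak's readings gave 0.99 percentage points for the next 4.0 d.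

5. Target consumes nothing in the listed steps, so I put epsilon at 16.0%.

6. I took doubled reagent to double that creep, not the whole yield. So I put zeta at 17.0%, which is a small gain for your cure.

7. I expected fresh catalyst to restart the flask. Oak's mean around 4.00 d was 12.5%. Put back in, with the target already made taken off the starting material, that gave a gain of 11 points, more than zeta's. I did not reckon delta, but I chose gamma.

The forecast gave 14.5% (13% to 16%), gamma, 17% (15% to 20%) for zeta and 15.5% (14% to 17%) for epsilon: “Fresh catalyst should therefore restart the reaction, making gamma the best remedy.”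

Oak gave 14.7% at 8.00 d. Gamma gained 8.3 points, the largest gain, against my 11 points. Zeta reached 16.6% and epsilon 15.6%.

    starting material + reagent + free catalyst → free catalyst + target (k = 1.62 × 10⁻⁴ M⁻² s⁻¹, Ea = 51.0 kJ mol⁻¹)
    second substrate + reagent + free catalyst → free catalyst + second product (k = 2.94 × 10⁻⁴ M⁻² s⁻¹, Ea = 54.0 kJ mol⁻¹)
    2 second substrate → homo dimer (k = 1.08 × 10⁻⁵ M⁻¹ s⁻¹, Ea = 77.0 kJ mol⁻¹)
    starting material ⇌ dormant form (K = 0.590, k = 1.94 × 10⁻⁵ s⁻¹, Ea = 98.0 kJ mol⁻¹, ΔH = −29.0 kJ mol⁻¹)
    2 free catalyst → spent catalyst (k = 0.00122 M⁻¹ s⁻¹, Ea = 63.0 kJ mol⁻¹)
    (constants at 35 °C)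

Oak's result gave a reach of 0.210 M⁻¹. The neighbour flask held 1.1 M of starting material on the same recipe, so c(reagent) was 1.98 M. The reach I had carried from oak's reading, 0.215 M⁻¹, times c(reagent) gave a first answer of 42.5%. Put back in once, it gave 33.5%. That neighbour flask stood at 34.2% after 8.00 d.

The numbers in the tables were computed with constants of no real substance.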